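The whole design rests on disconnecting the aryl ether bond O1–C8a of the upper (fisetinidol) pyran ring C. The key step, a copper-catalysed intramolecular O-arylation, closes this ring from an open-chain anti-1,3-diol, 1-aryl-2-benzyloxy-3-(2-bromo-4-benzyloxyphenyl)propane-1,3-diol, with all three stereocentres in place. It exploits that only the C2 hydroxyl can reach the brominated C8a of ring A: the C4 hydroxyl would give a four-membered ring and O3 is benzylated. The same C4 hydroxyl, set in an Evans glycolate aldol, directs the reduction that fixes C2 and finally leaves as water, so that the cation stabilised by the para O7 of ring A captures C8 of tribenzylafzelechin trans to O3.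

Key step: step 7

Assumption: (+)-afzelechin (17) is taken as a purchasable natural flavan-3-ol and carries the two lower stereocentres (2R,3S) into the target unchanged.

Step 1
Reactants: 1 (S)-4-benzyloxazolidin-2-one; 2 benzyloxyacetyl chloride
Product: 4 (S)-4-benzyl-3-[(benzyloxy)acetyl]oxazolidin-2-one, via N-lithio oxazolidinone 3 (not isolated)
Conditions: n-BuLi, THF, −78 °C; then 2, −78 → 0 °C
Reagents that add atoms: none
Why: N-acylation of the lithiated oxazolidinone by the acid chloride (standard acylation of an Evans auxiliary), which leaves the auxiliary stereocentre untouched.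

Step 2
Reactants: 5 2-bromo-4-hydroxybenzaldehyde
Product: 6 4-(benzyloxy)-2-bromobenzaldehyde
Conditions: BnBr, K2CO3, DMF, rt
Reagents that add atoms: benzyl bromide, BrCc1ccccc1
Why: Williamson ether synthesis on the phenoxide, to which the aldehyde and the aryl bromide are inert.

Step 3
Reactants: 4 (S)-4-benzyl-3-[(benzyloxy)acetyl]oxazolidin-2-one; 6 4-(benzyloxy)-2-bromobenzaldehyde
Product: 9 (S)-4-benzyl-3-[(2S,3R)-2-(benzyloxy)-3-[4-(benzyloxy)-2-bromophenyl]-3-hydroxypropanoyl]oxazolidin-2-one, via dibutylboron Z-enolate 7 (not isolated), via dibutylboron aldolate 8 (not isolated)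
Conditions: Bu2BOTf, Et3N, CH2Cl2, −78 → 0 °C; 6, −78 → 0 °C; then pH 7 buffer, MeOH, 30% H2O2, 0 °C
Reagents that add atoms: none
Why: Evans syn-aldol reaction, in which the Z-boron enolate reacts through a closed Zimmerman–Traxler chair on the face away from the auxiliary benzyl group, setting the benzyloxy-bearing carbon (future C3) as S and the carbinol (future C4) syn to it.

Step 4
Reactants: 9 the syn-aldol adduct
Product: 10 (2S,3R)-2-(benzyloxy)-3-[4-(benzyloxy)-2-bromophenyl]-3-hydroxy-N-methoxy-N-methylpropanamide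
Conditions: MeNH(OMe)·HCl, AlMe3, THF, −10 → 0 °C
Reagents that add atoms: N,O-dimethylhydroxylamine hydrochloride, CNOC.Cl
Why: Weinreb transamidation by the aluminium amide, assisted by the free β-hydroxyl, which touches neither stereocentre and returns auxiliary 1.

Step 5
Reactants: 10 the Weinreb amide; 11 4-bromo-1,2-bis(benzyloxy)benzene
Product: 13 (2S,3R)-2-(benzyloxy)-1-[3,4-bis(benzyloxy)phenyl]-3-[4-(benzyloxy)-2-bromophenyl]-3-hydroxypropan-1-one, via aryl Grignard reagent 12 (not isolated)
Conditions: 11, Mg, THF, 40 °C; then 10, THF, −20 → 0 °C (3 equiv of 12); aq NH4Cl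
Reagents that add atoms: none
Why: Weinreb ketone synthesis, in which the N-methoxy-N-methylamide accepts one aryl Grignard only (one further equivalent is consumed by the free hydroxyl) and the ring-A aryl bromide is inert to ArMgBr at 0 °C.

Step 6
Reactants: 13 the β-hydroxy ketone
Product: 15 (1R,2R,3R)-2-(benzyloxy)-1-[3,4-bis(benzyloxy)phenyl]-3-[4-(benzyloxy)-2-bromophenyl]propane-1,3-diol, via alkoxydiacetoxyborohydride 14 (not isolated)
Conditions: Me4NBH(OAc)3, MeCN/AcOH 1:1, −35 → −20 °C
Reagents that add atoms: none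
Why: Evans–Saksena reduction, in which the future C4 hydroxyl exchanges an acetate on boron and the bound hydride is delivered internally through a chair transition state, setting the new carbinol (future C2, R) 1,3-anti to that hydroxyl and therefore anti to O3.

Step 7
Reactants: 15 the anti-1,3-diol
Product: 16 (2R,3S,4R)-3,7-bis(benzyloxy)-2-[3,4-bis(benzyloxy)phenyl]chroman-4-ol (protected 2,3-trans-3,4-trans leucofisetinidin)
Conditions: CuI (10 mol %), 3,4,7,8-tetramethyl-1,10-phenanthroline (20 mol %), Cs2CO3 (2.5 equiv), toluene (0.02 M), 110 °C, argon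
Reagents that add atoms: none
Why: Ullmann-type etherification: the caesium alkoxide of the C2 hydroxyl binds phenanthroline-ligated monovalent copper, the C8a–Br bond adds oxidatively and C–O reductive elimination releases the chroman and the catalyst. The closest known reaction type is the copper-catalysed intramolecular O-arylation of secondary alcohols by aryl bromides, as used for chromans and flavans. Ring C closes as a six-membered ring by bonding O1 to the sp2 carbon C8a, the tether C2–C3–C4–C4a holding the alkoxide over the ortho C–Br bond. No stereocentre is formed: the C2–O bond is never broken, so C2 is retained, and with no carbonyl in the substrate neither retro-aldol cleavage nor epimerisation at C3 or C4 is open, which should leave the 2,3-trans-3,4-trans array intact. The step needs chemoselectivity among three oxygens and the substrate secures it: the C4 hydroxyl could only give a four-membered benzoxete, O3 is a benzyl ether so that no dihydrobenzofuran can form, and dilution disfavours intermolecular coupling.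

Step 8
Reactants: 17 (+)-afzelechin
Product: 18 (2R,3S)-5,7-bis(benzyloxy)-2-[4-(benzyloxy)phenyl]chroman-3-ol
Conditions: BnBr (3.3 equiv), K2CO3, DMF, 0 °C → rt
Reagents that add atoms: benzyl bromide, BrCc1ccccc1
Why: phenol-selective Williamson benzylation, since K2CO3 deprotonates only the three phenols and leaves the secondary 3-hydroxyl and both stereocentres untouched.

Step 9
Reactants: 16 the flavan-3,4-diol derivative; 18 tri-O-benzylafzelechin
Product: 20 (2R,3S)-5,7-bis(benzyloxy)-2-[4-(benzyloxy)phenyl]-8-{(2R,3S,4S)-3,7-bis(benzyloxy)-2-[3,4-bis(benzyloxy)phenyl]chroman-4-yl}chroman-3-ol, via flavan-4-yl cation 19 (not isolated)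
Conditions: 18 (4 equiv), TMSOTf (0.2 equiv), CH2Cl2, −78 → −30 °C; Et3N quench
Reagents that add atoms: none
Why: dehydrative Friedel–Crafts alkylation (the biomimetic proanthocyanidin coupling), in which the C4 hydroxyl ionises to a benzylic cation stabilised by the para O7 of ring A and is captured by C8 of the phloroglucinol-type ring of 18 on the face anti to the 3-benzyloxy group of the half-chair, which should set C4 as S (3,4-trans).

Step 10
Reactants: 20 the hepta-O-benzyl dimer
Product: 21 fisetinidol-(4α→8)-afzelechin (CNP0322555.1)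
Conditions: H2 (1 atm), Pd(OH)2/C, THF/MeOH/H2O, rt
Reagents that add atoms: none
Why: hydrogenolysis of the seven benzyl ethers under mild conditions that should spare the cyclic benzylic C–O bonds and the diarylmethine C4 and touch no stereocentre.

Compound list
1 | (S)-4-benzyloxazolidin-2-one | O=C1N[C@@H](Cc2ccccc2)CO1 | starting material
2 | benzyloxyacetyl chloride | ClC(=O)COCc1ccccc1 | starting material
3 | N-lithio (S)-4-benzyloxazolidin-2-one | [Li]N1C(=O)OC[C@@H]1Cc1ccccc1 | intermediate (not isolated)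
4 | (S)-4-benzyl-3-[(benzyloxy)acetyl]oxazolidin-2-one | O=C(COCc1ccccc1)N1C(=O)OC[C@@H]1Cc1ccccc1 | intermediate
5 | 2-bromo-4-hydroxybenzaldehyde | O=Cc1ccc(O)cc1Br | starting material
6 | 4-(benzyloxy)-2-bromobenzaldehyde | O=Cc1ccc(OCc2ccccc2)cc1Br | intermediate
7 | dibutylboron Z-enolate of 4 | CCCCB(CCCC)O/C(N1C(=O)OC[C@@H]1Cc1ccccc1)=C\OCc1ccccc1 | intermediate (not isolated)
8 | dibutylboron aldolate of 9 | O=C(N1C(=O)OC[C@@H]1Cc1ccccc1)[C@@H](OCc1ccccc1)[C@H](OB(CCCC)CCCC)c1ccc(OCc2ccccc2)cc1Br | intermediate (not isolated)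
9 | (S)-4-benzyl-3-[(2S,3R)-2-(benzyloxy)-3-[4-(benzyloxy)-2-bromophenyl]-3-hydroxypropanoyl]oxazolidin-2-one | O=C(N1C(=O)OC[C@@H]1Cc1ccccc1)[C@@H](OCc1ccccc1)[C@H](O)c1ccc(OCc2ccccc2)cc1Br | intermediate
10 | (2S,3R)-2-(benzyloxy)-3-[4-(benzyloxy)-2-bromophenyl]-3-hydroxy-N-methoxy-N-methylpropanamide | CON(C)C(=O)[C@@H](OCc1ccccc1)[C@H](O)c1ccc(OCc2ccccc2)cc1Br | intermediate
11 | 4-bromo-1,2-bis(benzyloxy)benzene | Brc1ccc(OCc2ccccc2)c(OCc2ccccc2)c1 | starting material
12 | [3,4-bis(benzyloxy)phenyl]magnesium bromide | Br[Mg]c1ccc(OCc2ccccc2)c(OCc2ccccc2)c1 | intermediate (not isolated)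
13 | (2S,3R)-2-(benzyloxy)-1-[3,4-bis(benzyloxy)phenyl]-3-[4-(benzyloxy)-2-bromophenyl]-3-hydroxypropan-1-one | O=C(c1ccc(OCc2ccccc2)c(OCc2ccccc2)c1)[C@@H](OCc1ccccc1)[C@H](O)c1ccc(OCc2ccccc2)cc1Br | intermediate
14 | tetramethylammonium alkoxydiacetoxyborohydride of 13 | O=C(c1ccc(OCc2ccccc2)c(OCc2ccccc2)c1)[C@@H](OCc1ccccc1)[C@H](O[BH-](OC(C)=O)OC(C)=O)c1ccc(OCc2ccccc2)cc1Br.C[N+](C)(C)C | intermediate (not isolated)
15 | (1R,2R,3R)-2-(benzyloxy)-1-[3,4-bis(benzyloxy)phenyl]-3-[4-(benzyloxy)-2-bromophenyl]propane-1,3-diol | O[C@H](c1ccc(OCc2ccccc2)c(OCc2ccccc2)c1)[C@@H](OCc1ccccc1)[C@H](O)c1ccc(OCc2ccccc2)cc1Br | intermediate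
16 | (2R,3S,4R)-3,7-bis(benzyloxy)-2-[3,4-bis(benzyloxy)phenyl]chroman-4-ol | O[C@@H]1c2ccc(OCc3ccccc3)cc2O[C@H](c2ccc(OCc3ccccc3)c(OCc3ccccc3)c2)[C@H]1OCc1ccccc1 | intermediate
17 | (+)-afzelechin, (2R,3S)-2-(4-hydroxyphenyl)chroman-3,5,7-triol | Oc1ccc(cc1)[C@H]1Oc2cc(O)cc(O)c2C[C@@H]1O | starting material
18 | (2R,3S)-5,7-bis(benzyloxy)-2-[4-(benzyloxy)phenyl]chroman-3-ol | C(c1ccccc1)Oc1ccc(cc1)[C@H]1Oc2cc(OCc3ccccc3)cc(OCc3ccccc3)c2C[C@@H]1O | intermediate
19 | (2R,3S)-3,7-bis(benzyloxy)-2-[3,4-bis(benzyloxy)phenyl]chroman-4-ylium triflate | [CH+]1c2ccc(OCc3ccccc3)cc2O[C@H](c2ccc(OCc3ccccc3)c(OCc3ccccc3)c2)[C@H]1OCc1ccccc1.[O-]S(=O)(=O)C(F)(F)F | intermediate (not isolated)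
20 | hepta-O-benzyl dimer, upper unit (2R,3S,4S), lower unit (2R,3S), linked C4 to C8 | C(c1ccccc1)Oc1ccc([C@H]2Oc3c(c(OCc4ccccc4)cc(OCc4ccccc4)c3[C@@H]3c4ccc(OCc5ccccc5)cc4O[C@H](c4ccc(OCc5ccccc5)c(OCc5ccccc5)c4)[C@H]3OCc3ccccc3)C[C@@H]2O)cc1 | intermediate
21 | (2R,3S)-8-[(2R,3S,4S)-2-(3,4-dihydroxyphenyl)-3,7-dihydroxychroman-4-yl]-2-(4-hydroxyphenyl)chroman-3,5,7-triol, fisetinidol-(4α→8)-afzelechin | Oc1ccc([C@H]2Oc3c(c(O)cc(O)c3[C@@H]3c4ccc(O)cc4O[C@H](c4ccc(O)c(O)c4)[C@H]3O)C[C@@H]2O)cc1 | target

Total step count: 10. Longest linear sequence: 8 steps (1, 3, 4, 5, 6, 7, 9, 10).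

Steps most likely to fail

Step 7. The electron-rich, ortho-substituted aryl bromide may add to copper too slowly, the 1,3-diol may sequester the catalyst, and reductive loss of bromine may outrun C–O bond formation. The fallback closes the same bond without a metal catalyst. It sets out from 15: lithium 2,2,6,6-tetramethylpiperidide (4 equiv) in THF at −78 °C deprotonates both hydroxyls and then the ring-A position between Br and OBn. On warming to −20 °C, loss of lithium bromide gives the 3-alkoxyaryne F1 as its dilithium dialkoxide. The C2 alkoxide adds to C8a, which is the aryne terminus meta to the alkoxy group and the only one the tether allows. Protonation of the C8 aryllithium on work-up returns to the route at 16.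

Step 9. Ionisation under acid may give poor facial selectivity at C4, attack through C6 of 18, and further alkylation of the product.

Step 6. Internal hydride delivery may be slow on the electron-rich aryl ketone, the 1,3-anti preference may be eroded by the α-benzyloxy group, and the acidic medium may ionise the benzylic hydroxyl. The fallback replaces 1,3-induction by 1,2-chelation control. It sets out from 13: silylation (TBSOTf, 2,6-lutidine, CH2Cl2, −78 °C) gives the silyl ether F2. Zn(BH4)2 in Et2O at −20 °C then reduces the ketone through the five-membered zinc chelate with the α-benzyloxy group, with hydride arriving anti to the C4 substituent, which should give the 1,2-anti alcohol F3. TBAF in THF removes the silyl group and returns to the route at 15.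

Further compounds
F1 | step 7 | dilithium dialkoxide of the 3-alkoxyaryne derived from 15 | [Li]O[C@H](c1ccc(OCc2ccccc2)c(OCc2ccccc2)c1)[C@@H](OCc1ccccc1)[C@H](O[Li])C1=CC=C(OCc2ccccc2)C#C1
F2 | step 6 | (2S,3R)-2-(benzyloxy)-1-[3,4-bis(benzyloxy)phenyl]-3-[4-(benzyloxy)-2-bromophenyl]-3-[(tert-butyldimethylsilyl)oxy]propan-1-one | O=C(c1ccc(OCc2ccccc2)c(OCc2ccccc2)c1)[C@@H](OCc1ccccc1)[C@H](O[Si](C)(C)C(C)(C)C)c1ccc(OCc2ccccc2)cc1Br
F3 | step 6 | (1R,2R,3R)-2-(benzyloxy)-1-[3,4-bis(benzyloxy)phenyl]-3-[4-(benzyloxy)-2-bromophenyl]-3-[(tert-butyldimethylsilyl)oxy]propan-1-ol | O[C@H](c1ccc(OCc2ccccc2)c(OCc2ccccc2)c1)[C@@H](OCc1ccccc1)[C@H](O[Si](C)(C)C(C)(C)C)c1ccc(OCc2ccccc2)cc1Br
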